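Ring C is disconnected in a [3+3] sense at O1–C2 and C4–C4a, and the C2–aryl bond is saved for last. The key step exploits the local symmetry of ring A: O1 and O7 both flank C8 (prenyl), and C4a and C6 are equivalent, so the bis(MOM) ether of 5-O-methyl-2-prenylresorcinol can only give the 8-prenyl isomer. In one flask, directed metalation at C4a, Negishi acylation with (E)-3-ethoxyacryloyl chloride (C4–C4a), then acid-triggered MOM loss and addition–elimination ring closure (O1–C2) should deliver the 8-prenylchromone. After O5-demethylation, the C2 stereocenter is set in the final step by rhodium-catalysed asymmetric conjugate addition of 4-methoxyphenylboronic acid.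

Key step: step 3

Remark: the stereodescriptor of the target corresponds to (2S) (priorities O1 > aryl > C3 > H); compounds 1, 2, 4, 7 and 14 are taken as purchased.

Step 1
Reactants: 1 5-methoxybenzene-1,3-diol; 2 chloromethyl methyl ether
Product: 3 1-methoxy-3,5-bis(methoxymethoxy)benzene
Conditions: NaH (2.4 equiv), 2 (2.4 equiv), DMF, 0 °C to rt
Reagents that add atoms: chloromethyl methyl ether, COCCl
Why: Williamson-type O-alkylation of the bis-phenoxide with the reactive α-chloro ether should give the bis(MOM) ether, whose acetal groups later direct both metalations and mask O1 and O7 in acid-labile form.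

Step 2
Reactants: 3 1-methoxy-3,5-bis(methoxymethoxy)benzene; 4 1-bromo-3-methylbut-2-ene (prenyl bromide)
Product: 6 5-methoxy-1,3-bis(methoxymethoxy)-2-(3-methylbut-2-en-1-yl)benzene, via aryllithium 5 (not isolated)
Conditions: n-BuLi, THF, 0 °C; CuBr·SMe2 (10 mol%), 4, −78 °C to rt
Reagents that add atoms: 1-bromo-3-methylbut-2-ene, CC(C)=CCBr
Why: Directed ortho-metalation should occur at the C–H between the two MOM ethers (two chelating directors, against one MOM and one weaker methoxy group at the other sites), and copper-catalysed allylic substitution at the primary carbon of prenyl bromide places the future C8 substituent on the symmetry axis of ring A.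

Step 3
Reactants: 6 5-methoxy-1,3-bis(methoxymethoxy)-2-(3-methylbut-2-en-1-yl)benzene; 7 (E)-3-ethoxyacryloyl chloride
Product: 12 7-hydroxy-5-methoxy-8-(3-methylbut-2-en-1-yl)-4H-chromen-4-one, via aryllithium 8 (not isolated), via arylzinc chloride 9 (not isolated), via ethoxy enone 10 (not isolated), via dihydroxy enone 11 (not isolated)
Conditions: n-BuLi, THF, 0 °C; ZnCl2, 0 °C to rt; 7, Pd(PPh3)4 (5 mol%), rt; then 3 M HCl in MeOH, 40 °C
Reagents that add atoms: (E)-3-ethoxyacryloyl chloride, CCO/C=C/C(=O)Cl
Why: A second directed ortho-metalation can only take place at the one remaining kind of ring C–H (C4a, equivalent to C6, flanked by OMOM and OMe), and after transmetalation to zinc a Negishi acylation (oxidative addition of 7 to zerovalent palladium, transmetalation, reductive elimination) forms C4–C4a by acyl substitution without conjugate addition to the β-ethoxy enone. Methanolic HCl then cleaves both MOM acetals, and the only hydroxyl ortho to the ketone, the one next to the prenyl group, adds to the β-carbon of the protonated vinylogous ester with loss of ethanol, which forms O1–C2; the closest known reaction type is the acid-induced cyclization of 2-hydroxyaryl β-alkoxyvinyl or β-aminovinyl ketones to chromones. Ring C closes in the 6-endo-trig mode followed by elimination, a net addition–elimination at C2. No stereocenter is formed, since C2 stays sp2 and becomes stereogenic only in step 5. The step needs regiocontrol of the ring closure (8- against 6-prenyl), secured by the symmetry of 6 and by the methyl ether that blocks O5; it also needs ring metalation in preference to the benzylic–allylic CH2, favoured by the two flanking oxygen directors, and survival of the prenyl group, for which the acid stage is kept mild and short.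

Step 4
Reactants: 12 7-hydroxy-5-methoxy-8-(3-methylbut-2-en-1-yl)-4H-chromen-4-one
Product: 13 5,7-dihydroxy-8-(3-methylbut-2-en-1-yl)-4H-chromen-4-one
Conditions: MgI2·OEt2 (4 equiv), THF, 60 °C; aqueous work-up
Reagents that add atoms: none
Why: Chelation-assisted ether cleavage, in which magnesium binds the C4 carbonyl and the peri 5-methoxy oxygen and iodide removes the methyl group by SN2, should be clean because 12 carries only this one methyl ether and no stereocenter yet, and the mild Lewis acid should leave the prenyl group uncyclized.

Step 5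
Reactants: 13 5,7-dihydroxy-8-(3-methylbut-2-en-1-yl)-4H-chromen-4-one; 14 4-methoxyphenylboronic acid
Product: 15 (2S)-5,7-dihydroxy-2-(4-methoxyphenyl)-8-(3-methylbut-2-en-1-yl)-2,3-dihydro-4H-chromen-4-one
Conditions: [Rh(OH)(cod)]2 (3 mol%), (S)-MeO-F12-BIPHEP (6.6 mol%), 14 (3 equiv), toluene/H2O 10:1, 30 °C
Reagents that add atoms: 4-methoxyphenylboronic acid, COc1ccc(B(O)O)cc1
Why: Hayashi–Miyaura asymmetric conjugate addition, in which an aryl–rhodium species formed by transmetalation inserts the C2=C3 bond of the chromone and the resulting oxa-π-allyl rhodium is protonated by water, should set C2 under control of the atropisomeric bisphosphine [(S)-2,2'-bis[bis(3,4,5-trifluorophenyl)phosphino]-6,6'-dimethoxy-1,1'-biphenyl; by analogy with (S)-BINAP–rhodium additions to cyclic enones the aryl group should reach the Re face of C2 (O1 > C3 > H), which gives (2S), and the (R)-ligand would be taken if the sense proved opposite], while the base-free, near-neutral medium keeps the phenols protonated and should prevent racemization by retro-oxa-Michael ring opening.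

Compound list
1 | 5-methoxybenzene-1,3-diol (5-methoxyresorcinol) | COc1cc(O)cc(O)c1 | starting material
2 | chloromethyl methyl ether | COCCl | starting material
3 | 1-methoxy-3,5-bis(methoxymethoxy)benzene | COCOc1cc(OC)cc(OCOC)c1 | intermediate
4 | 1-bromo-3-methylbut-2-ene (prenyl bromide) | CC(C)=CCBr | starting material
5 | [4-methoxy-2,6-bis(methoxymethoxy)phenyl]lithium | [Li]c1c(OCOC)cc(OC)cc1OCOC | intermediate
6 | 5-methoxy-1,3-bis(methoxymethoxy)-2-(3-methylbut-2-en-1-yl)benzene | COCOc1cc(OC)cc(OCOC)c1CC=C(C)C | intermediate
7 | (E)-3-ethoxyacryloyl chloride | CCO/C=C/C(=O)Cl | starting material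
8 | [6-methoxy-2,4-bis(methoxymethoxy)-3-(3-methylbut-2-en-1-yl)phenyl]lithium | COCOc1c([Li])c(OC)cc(OCOC)c1CC=C(C)C | intermediate
9 | chloro[6-methoxy-2,4-bis(methoxymethoxy)-3-(3-methylbut-2-en-1-yl)phenyl]zinc | COCOc1c([Zn]Cl)c(OC)cc(OCOC)c1CC=C(C)C | intermediate
10 | (E)-3-ethoxy-1-[6-methoxy-2,4-bis(methoxymethoxy)-3-(3-methylbut-2-en-1-yl)phenyl]prop-2-en-1-one | CCO/C=C/C(=O)c1c(OC)cc(OCOC)c(CC=C(C)C)c1OCOC | intermediate
11 | (E)-1-[2,4-dihydroxy-6-methoxy-3-(3-methylbut-2-en-1-yl)phenyl]-3-ethoxyprop-2-en-1-one | CCO/C=C/C(=O)c1c(OC)cc(O)c(CC=C(C)C)c1O | intermediate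
12 | 7-hydroxy-5-methoxy-8-(3-methylbut-2-en-1-yl)-4H-chromen-4-one | COc1cc(O)c(CC=C(C)C)c2occc(=O)c12 | intermediate
13 | 5,7-dihydroxy-8-(3-methylbut-2-en-1-yl)-4H-chromen-4-one | Oc1cc(O)c(CC=C(C)C)c2occc(=O)c12 | intermediate
14 | 4-methoxyphenylboronic acid | COc1ccc(B(O)O)cc1 | starting material
15 | (2S)-5,7-dihydroxy-2-(4-methoxyphenyl)-8-(3-methylbut-2-en-1-yl)-2,3-dihydro-4H-chromen-4-one | COc1ccc([C@@H]2CC(=O)c3c(O)cc(O)c(CC=C(C)C)c3O2)cc1 | target

Total step count: 5. Longest linear sequence: 5 steps (1 → 3 → 6 → 12 → 13 → 15).

Steps most likely to fail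

1. Step 5 (asymmetric conjugate arylation). The electron-rich chromone with two free hydroxyl groups may react too slowly. The acidic 7-hydroxyl may also protonate the aryl–rhodium intermediate and waste the boronic acid, or the product may lose enantiopurity by ring opening. Fallback: setting out from 13, the 7-hydroxyl is silylated selectively (TBSCl, imidazole, DMF, 0 °C; the chelated 5-hydroxyl stays free) to give 7-silyloxy chromone F1. The same rhodium-catalysed addition of 14 then gives silylated flavanone F2, and HF·pyridine in THF/pyridine at 0 °C removes the silyl group and comes back to the route at 15.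

2. Step 3 (key step). Deprotonation may occur at the benzylic–allylic CH2 of the prenyl group instead of on the ring. The hindered arylzinc may also couple sluggishly, or the acid stage may add HCl or the 7-hydroxyl across the prenyl double bond. Fallback: setting out from 6, electrophilic bromination (NBS, MeCN, −20 °C) gives aryl bromide F3, in which the metalation site is fixed. Bromine–lithium exchange (t-BuLi, THF, −78 °C) leads to 8, which is acylated directly with Weinreb amide F4 (from 7 and N,O-dimethylhydroxylamine hydrochloride, pyridine, CH2Cl2) to give 10. Dilute HCl in MeOH at rt in the same flask closes the ring, so the route is rejoined at 12.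

3. Step 4 (demethylation). The Lewis acid may promote addition of the free 7-hydroxyl to the prenyl double bond (dimethylchroman formation), or the ether cleavage may stall. Fallback: setting out from 12, acetylation (Ac2O, pyridine, rt) gives 7-acetate F5, in which O7 can no longer cyclize. Chelation-controlled cleavage of the peri methyl ether with BCl3 (CH2Cl2, −78 to 0 °C) gives 5-hydroxy 7-acetate F6, and methanolysis (K2CO3, MeOH, rt) comes back to the route at 13.

Further compounds
F1 | step 5 | 7-[(tert-butyldimethylsilyl)oxy]-5-hydroxy-8-(3-methylbut-2-en-1-yl)-4H-chromen-4-one | CC(C)=CCc1c(O[Si](C)(C)C(C)(C)C)cc(O)c2c(=O)ccoc12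
F2 | step 5 | (2S)-7-[(tert-butyldimethylsilyl)oxy]-5-hydroxy-2-(4-methoxyphenyl)-8-(3-methylbut-2-en-1-yl)-2,3-dihydro-4H-chromen-4-one | COc1ccc([C@@H]2CC(=O)c3c(O)cc(O[Si](C)(C)C(C)(C)C)c(CC=C(C)C)c3O2)cc1
F3 | step 3 | 2-bromo-1-methoxy-3,5-bis(methoxymethoxy)-4-(3-methylbut-2-en-1-yl)benzene | COCOc1c(Br)c(OC)cc(OCOC)c1CC=C(C)C
F4 | step 3 | (E)-3-ethoxy-N-methoxy-N-methylprop-2-enamide | CCO/C=C/C(=O)N(C)OC
F5 | step 4 | 5-methoxy-8-(3-methylbut-2-en-1-yl)-4-oxo-4H-chromen-7-yl acetate | COc1cc(OC(C)=O)c(CC=C(C)C)c2occc(=O)c12
F6 | step 4 | 5-hydroxy-8-(3-methylbut-2-en-1-yl)-4-oxo-4H-chromen-7-yl acetate | CC(=O)Oc1cc(O)c2c(=O)ccoc2c1CC=C(C)C
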